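## Structural features

The target is a drimane-type sesquiterpene joined through an ether oxygen to C7 of a coumarin; drimane numbering is used throughout (ring A: C1–C5 and C10; ring B: C5–C10; C11 is the oxymethylene on C9, C12 the methyl on C8). Ring A is a cyclohexanone whose carbonyl (C3) sits next to the quaternary C4 with two methyls, and rings A and B are trans-fused through C5 (H) and the quaternary C10 (methyl). Ring B holds the trisubstituted C7=C8 alkene and, at C9, the CH2O–aryl arm; C5, C10 and C9 are contiguous, with H5 anti to the C10 methyl and C11 also anti to it, so the arm is axial and H9 lies on the face of the angular methyl (5R,9R,10S). Fragile points are the coumarin lactone and its C3′=C4′ acceptor alkene (organometallics, hydrides, radicals), the β,γ-unsaturated C9 methine (acid moves the alkene to C8=C9) and the homoallylic aryl ether (strong base can expel the phenoxide). The real difficulty is twofold: the axial C9 arm, because borane, hydrogen or a proton reaches C9 from the open α face opposite the angular methyl and would leave the arm equatorial; and the C3(=O)–C4(CH3)2–C5 array inside an enantiopure trans-decalin. The key step exploits the second feature: a carbonyl carbon bonded to a carbon with two methyls is the retron of a tertiary radical, made by hydrogen-atom transfer to an isopropenyl group on C5, adding to a nitrile carbon (C3). Once the C3–C4 bond is cut in this way, ring B with its C5 isopropenyl group, C8 methyl and C7=C8 alkene is the carbon skeleton of (R)-carvone, which supplies C5 in the correct absolute configuration. In one sentence: ring A is closed last by an iron hydride hydrogen-atom-transfer radical cyclisation of an isopropenyl group onto a nitrile in a carvone-derived cyclohexene.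

## Logic of the disconnections

15 to 13 + 14. The O–C11 bond is cut. The lactone and acceptor alkene of 14 would not survive iron hydride radicals, sulfur ylides or organopalladium intermediates, so the phenol is attached last. This keeps the aromatic lactone out of every C–C bond-forming step. The forward step must substitute the β-branched primary alcohol of 13 without touching the C3 ketone or eliminating towards C9.

13 to 11 (through 12). The C3–C4 bond is cut and ring A is opened: C3 becomes a nitrile carbon and C4 the internal carbon of an isopropenyl group on C5. The cut is made here because C4 carries two methyls next to a carbonyl, which is what a tertiary radical adding to a nitrile produces. The gain is large: a bicyclic α-quaternary ketone becomes a monocyclic cyclohexene on which all three stereocentres sit, and both C4 methyls and the ketone arise in one event. The forward step demands hydrogen-atom transfer to the 1,1-disubstituted alkene in preference to C7=C8, radical addition to the nitrile faster than radical reduction, and side chains on C5 and C10 that are already trans.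

11 to 7 + 8 (through 9 and 10). The C9–H bond is cut. The hydrogen must arrive on the hindered β face of C9, so it is delivered intramolecularly from a diazene on the β face of C7, which in turn comes from allylic substitution of a spiro vinyl epoxide by 8. The gain is that the C9 stereocentre is reduced to the configuration of an epoxide and the C7=C8 alkene is regenerated automatically. The demands are ionisation of the C9–O bond with inversion, attack of 8 at C7 anti to palladium, and a suprafacial retro-ene loss of N2.

7 to 6. The C9–C11 and C11–O bonds are cut, returning the spiro-epoxide to the C9 ketone. A carbonyl addition anti to the axial C10 methyl places C11 on the α face, exactly where the target needs it. The gain is the removal of C11 and of the C9 stereocentre. The demand is a small nucleophile that adds 1,2 to a ketone flanked by a quaternary carbon and a methyl-bearing alkene carbon, in the presence of a nitrile.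

6 to 5 to 4. No skeletal bond is cut: the nitrile carbon C3 is traced back through the aldehyde of 5 to the terminal alkyne carbon of 4. A three-carbon arm ending in a radical acceptor cannot be put on C10 by conjugate addition without risking a second, intramolecular Michael closure onto the enone, whereas a propargyl arm goes on by plain alkylation. The demand is anti-Markovnikov hydration of the alkyne and an aldehyde-selective conversion to the nitrile beside a ketone.

4 to 2 + 3. The C10–C1 bond is cut. The enolate of 2 is alkylated on the face opposite the neighbouring isopropenyl group, which sets the quaternary C10 with the arm trans and the methyl cis to that group, the relationship of a trans-decalin. The demand is high facial selectivity in this alkylation.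

2 to 1. The C10–CH3 bond is cut. The methyl must go on before the arm, because the second electrophile decides the configuration at C10. 1 is a commercial terpene that already holds C5, the C8 methyl, the C7=C8 alkene and the future C4 carbon.

## Other disconnections considered

Alternative 1: the first idea is to cut O–C11 and to build the decalin conventionally from (S)-Wieland–Miescher ketone A1. Forward, A1 would be taken by reductive gem-dimethylation to the trans-dione A2, ring B would be elaborated (C8 methyl, C7=C8, one-carbon homologation of the C9 ketone) to 13, and the ether closed by Mitsunobu reaction with 14. The chosen plan is preferred because A2 has two ketones to differentiate and ring B needs several separate carbon and oxidation-level changes. More seriously, the usual ways of placing the C9 hydrogen in this series (hydroboration of a C9 methylene, hydrogenation, enolate protonation) act from the α face and should give the equatorial arm, so an extra inversion sequence would be needed. The route would be expected to exceed a dozen steps.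

Alternative 2: cut C4–C5 and C9–C10 together in a cationic bicyclisation of the (2Z,6E)-epoxyfarnesyl ether A3 (Lewis acid, low temperature) to the 3β-alcohol A4, followed by oxidation at C3. This is short, and the Z alkene should place C11 axially through a chair-chair fold. It is not preferred because every selectivity is decided in one step that cannot be steered. Proton loss from the C8 cation can give C7=C8, C8=C12 and C8=C9 isomers. The allylic aryl ether of A3 is itself ionisable by the Lewis acid. The electron-rich coumarin can intercept cations. The route also needs a geometrically pure Z,E-triene and a site- and enantioselective terminal epoxidation. The chosen plan fixes C5, C10, C9 and the alkene position one at a time.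

Alternative 3: cut C9–C11 in a [2,3]-Wittig–Still rearrangement of the 7α-stannylmethyl ether A5, which would give the ketal-protected alcohol A6 and, after deprotection, 13. The stereochemical logic (suprafacial transfer from the α face of C7 to the α face of C9, alkene returned to C7=C8) is as sound as in the chosen plan. It is not preferred because A5 requires a bicyclic 7α-allylic alcohol, reachable only by a 1,3-carbonyl transposition that starts with hydrazone formation at the C9 ketone between two fully substituted carbons. The C3 ketone must also be protected against BuLi, so the route would be at least four steps longer.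

Key step: step 7

## Route

Step 1
Reactants: 1 (R)-(−)-carvone
Product: 2 (5R,6S)-2,6-dimethyl-5-(prop-1-en-2-yl)cyclohex-2-en-1-one (used together with its 6-epimer)
Conditions: LiN(iPr)2, THF, −78 °C; then MeI, −78 to 0 °C
Reagents that add atoms: iodomethane, CI
Why: Kinetic deprotonation at the α′ carbon gives the cross-conjugated enolate, which is C-methylated (enolate alkylation). The new centre forms mainly trans to the isopropenyl group but is re-enolised in step 2, so its configuration does not matter; C5 of 1 is untouched.

Step 2
Reactants: 2 (5R,6S)-2,6-dimethyl-5-(prop-1-en-2-yl)cyclohex-2-en-1-one; 3 propargyl bromide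
Product: 4 (5S,6S)-2,6-dimethyl-6-(prop-2-yn-1-yl)-5-(prop-1-en-2-yl)cyclohex-2-en-1-one
Conditions: LiN(iPr)2, THF, −78 to 0 °C; then 3, DMPU, −78 to 23 °C
Reagents that add atoms: none
Why: Second α′-enolate alkylation with an activated propargylic electrophile. The electrophile enters on the enolate face opposite the adjacent isopropenyl group, so the propargyl arm (future C1) ends trans and the methyl cis to it, which is the C5/C10 relationship of a trans-decalin.

Step 3
Reactants: 4 (5S,6S)-2,6-dimethyl-6-(prop-2-yn-1-yl)-5-(prop-1-en-2-yl)cyclohex-2-en-1-one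
Product: 5 3-[(1S,6S)-1,3-dimethyl-2-oxo-6-(prop-1-en-2-yl)cyclohex-3-en-1-yl]propanal
Conditions: CpRu(MeCN)3PF6 (5 mol %), 5,5′-bis(trifluoromethyl)-2,2′-bipyridine (5 mol %), N-methylpyrrolidinone/H2O (4:1), 25 °C
Reagents that add atoms: water, O
Why: Ruthenium vinylidene-mediated anti-Markovnikov hydration of a terminal alkyne: water adds to the vinylidene α-carbon and tautomerisation gives the aldehyde. The enone and the isopropenyl alkene cannot form vinylidenes and stay intact.

Step 4
Reactants: 5 3-[(1S,6S)-1,3-dimethyl-2-oxo-6-(prop-1-en-2-yl)cyclohex-3-en-1-yl]propanal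
Product: 6 3-[(1S,6S)-1,3-dimethyl-2-oxo-6-(prop-1-en-2-yl)cyclohex-3-en-1-yl]propanenitrile
Conditions: Ph2P(O)ONH2 (1.2 equiv), toluene, 85 °C
Reagents that add atoms: O-(diphenylphosphinyl)hydroxylamine, NOP(=O)(c1ccccc1)c1ccccc1
Why: The aldehyde condenses to an O-phosphinyl aldoxime, which eliminates diphenylphosphinic acid to the nitrile (one-step aldehyde-to-nitrile conversion). The conjugated C9 ketone, flanked by a quaternary carbon, should not condense.

Step 5
Reactants: 6 3-[(1S,6S)-1,3-dimethyl-2-oxo-6-(prop-1-en-2-yl)cyclohex-3-en-1-yl]propanenitrile
Product: 7 3-[(3S,7S,8S)-4,8-dimethyl-7-(prop-1-en-2-yl)-1-oxaspiro[2.5]oct-4-en-8-yl]propanenitrile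
Conditions: Me3S+ I−, KN(SiMe3)2, THF, 0 °C; then 6, 0 to 23 °C
Reagents that add atoms: trimethylsulfonium iodide, C[S+](C)C.[I-]
Why: Corey–Chaykovsky epoxidation: the sulfonium ylide adds 1,2 to the enone carbonyl and the betaine closes with loss of Me2S. Attack should occur anti to the axial C10 methyl (axial attack on the conformer with equatorial isopropenyl and cyanoethyl groups), placing C11 on the α face and oxygen on the β face of C9. The nitrile α-hydrogens are far less acidic than the sulfonium salt and are left alone.

Step 6
Reactants: 7 3-[(3S,7S,8S)-4,8-dimethyl-7-(prop-1-en-2-yl)-1-oxaspiro[2.5]oct-4-en-8-yl]propanenitrile; 8 2-nitro-N′-(propan-2-ylidene)benzenesulfonohydrazide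
Product: 11 3-[(1S,2R,6S)-2-(hydroxymethyl)-1,3-dimethyl-6-(prop-1-en-2-yl)cyclohex-3-en-1-yl]propanenitrile, via allylic sulfonylhydrazone 9 (not isolated), via allylic diazene 10 (not isolated)
Conditions: Pd2(dba)3 (2.5 mol %), PPh3 (12 mol %), 8 (1.2 equiv), THF, 23 °C; then CF3CH2OH/H2O (1:1), 23 °C
Reagents that add atoms: none
Why: Tsuji–Trost substitution of a vinyl epoxide followed by allylic diazene rearrangement. Zerovalent palladium ionises the C9–O bond with inversion (Pd on the α face) and the acidic N–H of 8 attacks the unhindered C7 terminus anti to Pd, on the β face; hydrolysis of the hydrazone, loss of the sulfinic acid and a suprafacial retro-ene loss of N2 then deliver hydrogen to the β face of C9 and return the alkene to C7=C8. C9 ends with C11 α, anti to the C10 methyl, the configuration that delivery of hydrogen from the open α face cannot give.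

Step 7
Reactants: 11 3-[(1S,2R,6S)-2-(hydroxymethyl)-1,3-dimethyl-6-(prop-1-en-2-yl)cyclohex-3-en-1-yl]propanenitrile
Product: 13 (4aS,5R,8aR)-5-(hydroxymethyl)-1,1,4a,6-tetramethyl-3,4,4a,5,8,8a-hexahydronaphthalen-2(1H)-one, via ketimine 12 (not isolated)
Conditions: Fe(acac)3 (30 mol %), PhSiH3 (2.5 equiv), EtOH (0.02 M), 60 °C; then 1 M aq HCl, THF, 23 °C
Reagents that add atoms: water, O
Why: An iron hydride formed from Fe(acac)3, PhSiH3 and EtOH transfers a hydrogen atom to the CH2 terminus of the isopropenyl group (Mukaiyama-type metal-hydride hydrogen-atom transfer), giving the tertiary C4 radical that now carries both methyls. This nucleophilic radical adds to the nitrile carbon in a 6-exo-dig closure that forms the C3–C4 bond and ring A; the iminyl radical is reduced by divalent iron and protonated by EtOH to ketimine 12, which aqueous acid hydrolyses to the C3 ketone. The closest known reaction type is the iron hydride initiated cyclisation of alkenyl nitriles to α-quaternary cyclic ketones. Ring A closes through a chair-like transition state in which the C4 radical on C5 and the cyanoethyl arm on C10 are both equatorial on ring B, so the trans ring fusion follows from the C5/C10 relationship set in step 2. No new stereocentre is created (C4 bears two identical methyls), and C5, C9 and C10 are spectators. The step needs hydrogen-atom transfer to the 1,1-disubstituted alkene in preference to the trisubstituted C7=C8 alkene, which the less hindered terminal CH2 secures, and cyclisation faster than reduction of the radical, which is helped by the quaternary C10 (Thorpe–Ingold effect), by dilution and by the absence of any other acceptor within reach (addition to C7 or C8 would give a four-membered or a bridged ring). The primary alcohol is inert under these conditions, and the coumarin, itself a radical acceptor, is not yet present.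

Step 8
Reactants: 13 (4aS,5R,8aR)-5-(hydroxymethyl)-1,1,4a,6-tetramethyl-3,4,4a,5,8,8a-hexahydronaphthalen-2(1H)-one; 14 7-hydroxy-2H-chromen-2-one (umbelliferone)
Product: 15 7-{[(1R,4aR,8aS)-2,5,5,8a-tetramethyl-6-oxo-1,4,4a,5,6,7,8,8a-octahydronaphthalen-1-yl]methoxy}-2H-chromen-2-one
Conditions: PPh3, iPrO2CN=NCO2iPr (DIAD), THF, 0 to 40 °C
Reagents that add atoms: none
Why: Mitsunobu etherification: the primary C11 alcohol is activated as its alkoxyphosphonium salt and displaced by the phenoxide of 14 (pKa about 8) in an SN2 step at a carbon that is not stereogenic. The C9 centre, the C3 ketone and the lactone are not involved.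

## Compound list

1 | (R)-(−)-carvone, (5R)-2-methyl-5-(prop-1-en-2-yl)cyclohex-2-en-1-one | CC1=CC[C@@H](C(C)=C)CC1=O | starting material
2 | (5R,6S)-2,6-dimethyl-5-(prop-1-en-2-yl)cyclohex-2-en-1-one (major epimer; 6-epimer carried along) | CC1=CC[C@@H](C(C)=C)[C@H](C)C1=O | intermediate
3 | propargyl bromide (3-bromoprop-1-yne) | BrCC#C | starting material
4 | (5S,6S)-2,6-dimethyl-6-(prop-2-yn-1-yl)-5-(prop-1-en-2-yl)cyclohex-2-en-1-one (propargyl trans to isopropenyl) | CC1=CC[C@@H](C(C)=C)[C@](C)(CC#C)C1=O | intermediate
5 | 3-[(1S,6S)-1,3-dimethyl-2-oxo-6-(prop-1-en-2-yl)cyclohex-3-en-1-yl]propanal | CC1=CC[C@@H](C(C)=C)[C@](C)(CCC=O)C1=O | intermediate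
6 | 3-[(1S,6S)-1,3-dimethyl-2-oxo-6-(prop-1-en-2-yl)cyclohex-3-en-1-yl]propanenitrile | CC1=CC[C@@H](C(C)=C)[C@](C)(CCC#N)C1=O | intermediate
7 | 3-[(3S,7S,8S)-4,8-dimethyl-7-(prop-1-en-2-yl)-1-oxaspiro[2.5]oct-4-en-8-yl]propanenitrile (epoxide CH2 anti to the ring methyl on the neighbouring quaternary carbon) | CC1=CC[C@@H](C(C)=C)[C@](C)(CCC#N)[C@]12CO2 | intermediate
8 | 2-nitro-N′-(propan-2-ylidene)benzenesulfonohydrazide | CC(C)=NNS(=O)(=O)c1ccccc1[N+](=O)[O-] | starting material
9 | N-[(1S,4S,5S)-4-(2-cyanoethyl)-3-(hydroxymethyl)-2,4-dimethyl-5-(prop-1-en-2-yl)cyclohex-2-en-1-yl]-2-nitro-N′-(propan-2-ylidene)benzenesulfonohydrazide | CC1=C(CO)[C@@](C)(CCC#N)[C@H](C(C)=C)C[C@@H]1N(N=C(C)C)S(=O)(=O)c1ccccc1[N+](=O)[O-] | intermediate (not isolated)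
10 | 3-[(1S,4S,6S)-4-diazenyl-2-(hydroxymethyl)-1,3-dimethyl-6-(prop-1-en-2-yl)cyclohex-2-en-1-yl]propanenitrile | CC1=C(CO)[C@@](C)(CCC#N)[C@H](C(C)=C)C[C@@H]1N=N | intermediate (not isolated)
11 | 3-[(1S,2R,6S)-2-(hydroxymethyl)-1,3-dimethyl-6-(prop-1-en-2-yl)cyclohex-3-en-1-yl]propanenitrile | CC1=CC[C@@H](C(C)=C)[C@](C)(CCC#N)[C@@H]1CO | intermediate
12 | [(1R,4aR,8aS)-6-imino-2,5,5,8a-tetramethyl-1,4,4a,5,6,7,8,8a-octahydronaphthalen-1-yl]methanol | CC1=CC[C@H]2C(C)(C)C(=N)CC[C@]2(C)[C@@H]1CO | intermediate (not isolated)
13 | (4aS,5R,8aR)-5-(hydroxymethyl)-1,1,4a,6-tetramethyl-3,4,4a,5,8,8a-hexahydronaphthalen-2(1H)-one | CC1=CC[C@H]2C(C)(C)C(=O)CC[C@]2(C)[C@@H]1CO | intermediate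
14 | 7-hydroxy-2H-chromen-2-one (umbelliferone) | Oc1ccc2ccc(=O)oc2c1 | starting material
15 | 7-{[(1R,4aR,8aS)-2,5,5,8a-tetramethyl-6-oxo-1,4,4a,5,6,7,8,8a-octahydronaphthalen-1-yl]methoxy}-2H-chromen-2-one | CC1=CC[C@H]2C(C)(C)C(=O)CC[C@]2(C)[C@@H]1COc1ccc2ccc(=O)oc2c1 | target

## Step count and least certain steps

Total step count: 8. Longest linear sequence: 8 steps (1 to 15); 3, 8 and 14 are purchased and no protecting group is used.

Step 7 (key step). The most likely failure is reduction of the tertiary radical before it cyclises, because 6-exo addition to a nitrile is slow and reversible; hydrogen-atom transfer to the C7=C8 alkene is a second possible leak. The fallback sets out from 11 and comes back at 15. iBu2AlH (toluene, −78 °C) would reduce the nitrile to the hydroxy aldehyde F1. The same Fe(acac)3/PhSiH3 conditions would then close ring A by radical addition to the aldehyde, a much faster acceptor whose alkoxy radical is trapped by reduction, giving the diol F2 as a mixture of C3 epimers. Mitsunobu reaction with 14 should be selective for the primary C11 hydroxyl over the secondary one next to C4 and give the hydroxy ether F3. Dess–Martin oxidation of the C3 carbinol then returns to 15.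

Step 6. The most likely failure is loss of the π-allyl intermediate by β-hydride elimination, or isomerisation of the vinyl epoxide, before the hydrazone attacks, because ionisation creates a hindered, fully substituted allyl terminus. The fallback sets out from 7 and comes back at 11. 4-Methoxyphenol with K2CO3 (DMF, 80 °C) would open the epoxide at C11 to the tertiary allylic alcohol F4. Pyridinium chlorochromate (C5H5NH)[CrO3Cl] would effect the oxidative 1,3-transposition to the enone F5 (C7 ketone, C8=C9). TsNHNH2 would give the tosylhydrazone F6. Catecholborane then NaOAc should add hydride to C7 from the α (axial) face, and the β-diazene so formed should transfer hydrogen to the β face of C9 with return of the alkene to C7=C8, giving the 4-methoxyphenyl ether F7. (NH4)2Ce(NO3)6 would remove the aryl group and return to 11.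

Step 5. The most likely failure is that the ylide does not add to the C9 carbonyl, which lies between a quaternary carbon and a methyl-bearing alkene carbon, and instead deprotonates the γ position (C6). The fallback sets out from 6 and comes back at 7. It replaces the reversible ylide addition by an irreversible carbenoid addition: ClCH2Li, generated in situ from ICH2Cl and MeLi·LiBr at −78 °C, should add from the same α face and give, after quench, the chlorohydrin F8. K2CO3 in MeOH would close F8 to 7.

Step 8. The most likely failure is slow substitution at the β-branched C11, which lets alkylation of the reduced azodicarboxylate or elimination towards C9 compete. The fallback sets out from 13 and comes back at 15. MsCl/Et3N would give the mesylate F9, and Cs2CO3 with 14 in DMF at 70 °C would displace it to 15.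

## Further compounds

F1 | step 7 | 3-[(1S,2R,6S)-2-(hydroxymethyl)-1,3-dimethyl-6-(prop-1-en-2-yl)cyclohex-3-en-1-yl]propanal | CC1=CC[C@@H](C(C)=C)[C@](C)(CCC=O)[C@@H]1CO
F2 | step 7 | (4aS,5R,8aR)-5-(hydroxymethyl)-1,1,4a,6-tetramethyl-1,2,3,4,4a,5,8,8a-octahydronaphthalen-2-ol (both C2 epimers) | CC1=CC[C@H]2C(C)(C)C(O)CC[C@]2(C)[C@@H]1CO
F3 | step 7 | 7-{[(1R,4aR,8aS)-6-hydroxy-2,5,5,8a-tetramethyl-1,4,4a,5,6,7,8,8a-octahydronaphthalen-1-yl]methoxy}-2H-chromen-2-one (both C6 epimers) | CC1=CC[C@H]2C(C)(C)C(O)CC[C@]2(C)[C@@H]1COc1ccc2ccc(=O)oc2c1
F4 | step 6 | 3-[(1S,2S,6S)-2-hydroxy-2-[(4-methoxyphenoxy)methyl]-1,3-dimethyl-6-(prop-1-en-2-yl)cyclohex-3-en-1-yl]propanenitrile | CC1=CC[C@@H](C(C)=C)[C@](C)(CCC#N)[C@]1(O)COc1ccc(OC)cc1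
F5 | step 6 | 3-[(1S,6S)-2-[(4-methoxyphenoxy)methyl]-1,3-dimethyl-4-oxo-6-(prop-1-en-2-yl)cyclohex-2-en-1-yl]propanenitrile | CC1=C(COc2ccc(OC)cc2)[C@@](C)(CCC#N)[C@H](C(C)=C)CC1=O
F6 | step 6 | N′-[(4S,5S)-4-(2-cyanoethyl)-3-[(4-methoxyphenoxy)methyl]-2,4-dimethyl-5-(prop-1-en-2-yl)cyclohex-2-en-1-ylidene]-4-methylbenzenesulfonohydrazide | CC1=C(COc2ccc(OC)cc2)[C@@](C)(CCC#N)[C@H](C(C)=C)CC1=NNS(=O)(=O)c1ccc(C)cc1
F7 | step 6 | 3-[(1S,2R,6S)-2-[(4-methoxyphenoxy)methyl]-1,3-dimethyl-6-(prop-1-en-2-yl)cyclohex-3-en-1-yl]propanenitrile | CC1=CC[C@@H](C(C)=C)[C@](C)(CCC#N)[C@@H]1COc1ccc(OC)cc1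
F8 | step 5 | 3-[(1S,2S,6S)-2-(chloromethyl)-2-hydroxy-1,3-dimethyl-6-(prop-1-en-2-yl)cyclohex-3-en-1-yl]propanenitrile | CC1=CC[C@@H](C(C)=C)[C@](C)(CCC#N)[C@]1(O)CCl
F9 | step 8 | [(1R,4aR,8aS)-2,5,5,8a-tetramethyl-6-oxo-1,4,4a,5,6,7,8,8a-octahydronaphthalen-1-yl]methyl methanesulfonate | CC1=CC[C@H]2C(C)(C)C(=O)CC[C@]2(C)[C@@H]1COS(C)(=O)=O
A1 | alternative 1 | (S)-Wieland–Miescher ketone, (8aS)-8a-methyl-3,4,8,8a-tetrahydronaphthalene-1,6(2H,7H)-dione | C[C@]12CCC(=O)C=C1CCCC2=O
A2 | alternative 1 | (4aS,8aS)-5,5,8a-trimethyloctahydronaphthalene-1,6-dione (trans-fused) | O=C1CCC[C@H]2C(C)(C)C(=O)CC[C@]12C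
A3 | alternative 2 | 7-{[(2Z,6E)-9-[(2S)-3,3-dimethyloxiran-2-yl]-3,7-dimethylnona-2,6-dien-1-yl]oxy}-2H-chromen-2-one | CC1(C)O[C@H]1CC/C(C)=C/CC/C(C)=C\COc1ccc2ccc(=O)oc2c1
A4 | alternative 2 | 7-{[(1R,4aR,6S,8aS)-6-hydroxy-2,5,5,8a-tetramethyl-1,4,4a,5,6,7,8,8a-octahydronaphthalen-1-yl]methoxy}-2H-chromen-2-one | CC1=CC[C@H]2C(C)(C)[C@@H](O)CC[C@]2(C)[C@@H]1COc1ccc2ccc(=O)oc2c1
A5 | alternative 3 | 7α-[(tributylstannyl)methoxy]-11-nordrim-8-ene 3-ethylene ketal (5α-H, 10β-CH3) | CC1=C[C@@]2(C)CCC3(OCCO3)C(C)(C)[C@@H]2C[C@H]1OC[Sn](CCCC)(CCCC)CCCC
A6 | alternative 3 | ethylene ketal (1,3-dioxolane at C3) of 13 | CC1=CC[C@H]2C(C)(C)C3(OCCO3)CC[C@]2(C)[C@@H]1CO
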